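# Proposed synthesis of (3S,5R,8R,3'S,5'R,6'S)-5,8-epoxy-5,8,5',6'-tetrahydro-β,β-carotene-3,3',5',6'-tetrol (26)

## The problem

Compound 26 joins two different oxygenated trimethylcyclohexane rings through an all-E chain of eight conjugated double bonds (C9=C10 to C7'=C8'), so the chain must be assembled unsymmetrically and every new double bond must end up E. Six stereocentres have to be set, C3, C5 and C8 in the furanoid half and C3', C5' and C6' in the triol half, and both rings show the same pattern of a secondary carbinol at C3 and a tertiary oxygen at C5 trans to it. A C3 stereocentre can therefore direct C5 through a chair, and C5 together with the quaternary C1 can direct an addition to C6; C8 lies across the ring oxygen from C5, sees only the difference between a methyl group and a ring methylene, and is the centre least open to substrate control. C5, C6' and their neighbour C1 are fully substituted, so bonds to them are best made intramolecularly or with slim nucleophiles. The polyene is sensitive to light, oxygen and acid: the tertiary C6' hydroxyl is allylic to the whole chain and ionises with acid to a polyenyl cation that the C5' or C3' oxygen captures, and the doubly allylic C8–O bond epimerises in the same way, so the end of the route must be neutral or basic and the protecting groups must leave with fluoride. The feature that invites the key step is the C5'–C6' bond of the triol ring: it carries two cis oxygens, C6' is flanked by the quaternary C1' and maps onto an aldehyde without α-hydrogen, C5' maps onto a methyl ketone, and together these are the retron of a reductive pinacol ring closure of an acyclic 1,6-keto aldehyde whose only stereocentre is C3'. A second feature is that the dihydrofuran of the other half (O–C8 bond, C6=C7) is the cyclodehydrated isomer of this same diol (C6–OH, C7=C8), so one ring synthesis can serve both ends.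

## Retrosynthesis

**26 from 25.** The three silyl ethers of 25 are removed last with fluoride. Silyl groups are chosen throughout because no acidic or reductive unmasking would leave the C6' carbinol and the C8–O bond intact.

**25 from 19 and 23 (C11'=C12').** The chain is cut into the C15 sulfone 19 and the C25 aldehyde 23. This disubstituted double bond is preferred to C15=C15', which would need two different C20 halves with long separate routes. It is also preferred to the trisubstituted C9'=C10', whose geometry an olefination controls poorly. The 11'-cis isomer is strained by the C13' methyl group and relaxes on heating, so a Julia–Kocienski coupling followed by thermal equilibration is asked to deliver the E bond under base only.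

**23 from 22 (O–C8).** The dihydrofuran is opened to the hydroxy silyl ether 22, the same end group as in 19. The forward step is an acid-induced cyclodehydration through the cation known from the epoxide-to-furanoid rearrangement. This removes a second ring synthesis from a second chiral source. The cost is that C8 is not controlled: closure on either face of C8 is expected, so 23 has to be separated chromatographically, and the fraction of opposite C8 configuration has to be returned to the acid or given up.

**22 from 19 and 20 (C11=C12).** The same sulfone 19 is joined to the commercial, symmetrical C10 dialdehyde 20. The forward reaction must stop at mono-olefination, which an excess of 20 secures.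

**19 from 14 and 15 (C6–C7).** The sulfone comes from the dienol 17 and this from the propargylic alcohol 16, which is cut between the ring and the side chain into ketone 14 and the commercial enynol 15. An olefination at C7=C8 is ruled out because C6 is a fully substituted carbinol. The acetylide is slim enough for the doubly α-quaternary ketone, its axial entry sets C6, and 15 brings C7 to C11 with the C9=C10 geometry in place.

**14 from 12.** The ketone 14 is the silyl ether of the hydroxy ketone 13, which is the oxidation product of the diol 12. Only the ring and the C5 carbinol of 12 survive into later compounds.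

**12 from 11 (C5–C6, key step).** The cis diol is opened to the acyclic keto aldehyde 11. Against a dihydroxylation or epoxide hydrolysis of a preformed cyclohexene, this cut derives the ring and C5 from one acyclic stereocentre and needs no facial selection on a trisubstituted alkene.

**11 from 1, 2 and 5.** The methyl ketone comes from ozonolysis of the isopropenyl group of 9 and the aldehyde from the nitrile of 7. The carbon chain of 6 is cut at C2–C3 (epoxide 4 plus isobutyronitrile 5) and at C4–C5 ((R)-epichlorohydrin 1 plus the Grignard reagent 2). A nitrile is preferred to an ester because a γ-hydroxy ester with a gem-dimethyl group would lactonise. The Grignard opening is placed first because its regiochemistry on 1 is unambiguous. This order requires the (R) enantiomer of 1.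

## Roads not taken

**Alternative 1:** The cut is made at C14'–C15' and C14–C15 with a two-carbon linchpin. Ethynyltrimethylsilane A4 would be coupled (Sonogashira) with the triol-end tetraenyl iodide A2, desilylated in the same flask and coupled with the furanoid trienyl iodide A3 to give the 15,15'-didehydro compound A1. Semihydrogenation over Pd/CaCO3 poisoned with Pb(OAc)2 and thermal cis-to-trans isomerisation of the central bond would follow.
- Merits: it is the most convergent assembly (C19 + C2 + C19). The couplings are nearly neutral and tolerate the tertiary allylic alcohol and the dihydrofuran. The central cis bond is the one that isomerises most cleanly.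
- Weak points: A2 and A3 are light- and heat-sensitive polyenyl iodides that each need a long stereodefined synthesis. The one-flask double coupling risks oxidative alkyne dimerisation and symmetrical products. The partial hydrogenation must spare eight other double bonds. The plan is silent on the six stereocentres.
- Comparison: in convergence this road is better than the chosen one. The chosen plan sets against it a commercial C10 centre piece, one C15 sulfone used twice, no polyenyl halides, and a solution of the ring stereochemistry that this road would still need.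

**Alternative 2:** The cut is the C6'–O bond of a cyclic carbonate. Zerovalent palladium would ionise the allylic C6'–O bond of the anti-epoxy dienoate A6 with inversion, the C5' alkoxide would take up CO2, and the carbonate oxygen would return to C6' anti to the metal, giving the cis-carbonate A5 with net retention.
- Merits: the oxygen switch is stereospecific, the chain is already attached when C6' is set, and the carbonate protects the diol. In these respects it is shorter than steps 10 to 11 here.
- Weak points: C6' is a fully substituted allyl terminus next to the quaternary C1', so attack at the C8' end and β-hydride loss compete. A6 is itself prone to the acid-induced furanoid rearrangement. The anti configuration of A6 rests on an epoxidation with limited facial bias from the C3' oxygen. The carbonate needs a separate basic cleavage, and the furanoid half is not addressed.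
- Comparison: A5 reaches a C15 triol unit in fewer operations once A6 is in hand. The chosen plan sets against it that every ring stereocentre follows from one inexpensive stereocentre through conformationally defined steps, that no substitution at a hindered tertiary allylic carbon is needed, and that the same intermediate also yields the furanoid half.

**Alternative 3:** The cut is the O–C8 bond, made by axis-to-centre chirality transfer. AuCl3 would activate the C7=C8 bond of the hydroxy vinylallene A8, the C5 hydroxyl would add to C8 in a 5-endo closure, and protodemetallation would give the furanoid C15 bis-silyl ether A7 with C6=C7 in place.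
- Merits: of the four plans this is the only one that sets C8 by design, under mild and neutral conditions. In this respect it is clearly better than step 15 of the chosen route.
- Weak points: for the 8R centre A8 must carry the C9 substituent of C8 on the face of the C5 oxygen (the 6S axis), the opposite of the allenic end groups found in nature, so the stereoselective construction of the allene becomes the real task and adds steps. A vinylallene under AuCl3 catalysis can also undergo Nazarov-type carbocyclisation or lose its axial configuration. The triol half is left open.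
- Comparison: the chosen plan gives away control of C8. It sets against this that the dihydrofuran arises in one step from a compound already on the route, that material of the wrong C8 configuration can be returned to the same step, and that no separate allene synthesis or second ring synthesis is required.

Key step: step 7

Remark on the chemistry: locants are carotenoid locants (unprimed for the furanoid half, primed for the triol half of 25 and 26); intermediates up to 19, which serve both halves, carry unprimed locants. TBS = tert-butyldimethylsilyl, TES = triethylsilyl, PT = 1-phenyl-1H-tetrazol-5-yl.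
Remark on the chemistry: metallated forms of numbered compounds (lithiated nitrile, acetylide, sulfonyl carbanion) are not numbered separately.

## Steps

Step 1
Reactants: 1 (R)-epichlorohydrin; 2 isopropenylmagnesium bromide
Product: 3 (R)-1-chloro-4-methylpent-4-en-2-ol
Conditions: CuI (10 mol %), THF, −40 → −20 °C; aq. NH4Cl
Reagents that add atoms: none
Why: CuI-catalysed Grignard opening of a terminal epoxide at its unsubstituted carbon; chloride is not displaced at this temperature and no bond to the stereocentre is touched, so the configuration of 1 is carried over.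

Step 2
Reactants: 3 (R)-1-chloro-4-methylpent-4-en-2-ol
Product: 4 (R)-2-(2-methylprop-2-en-1-yl)oxirane
Conditions: NaOH (powder), Et2O, rt; distillation
Reagents that add atoms: none
Why: Intramolecular Williamson ether synthesis of a chlorohydrin; the alkoxide attacks the CH2Cl carbon, so the carbinol stereocentre is unchanged.

Step 3
Reactants: 4 (R)-2-(2-methylprop-2-en-1-yl)oxirane; 5 isobutyronitrile
Product: 6 (R)-4-hydroxy-2,2,6-trimethylhept-6-enenitrile
Conditions: 5 (1.3 equiv), LiN(i-Pr)2 (1.2 equiv), THF, −78 °C; then 4, −78 °C → rt; aq. NH4Cl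
Reagents that add atoms: none
Why: Alkylation of a lithiated nitrile by a terminal epoxide at the CH2 terminus; the nitrile cannot lactonise as an ester would, the slight excess of nitrile leaves no free amide base to isomerise the epoxide, and the stereocentre is not involved.

Step 4
Reactants: 6 (R)-4-hydroxy-2,2,6-trimethylhept-6-enenitrile
Product: 7 (R)-4-(TBS-oxy)-2,2,6-trimethylhept-6-enenitrile
Conditions: TBSCl, imidazole, DMF, rt
Reagents that add atoms: tert-butyldimethylsilyl chloride, CC(C)(C)[Si](C)(C)Cl
Why: Standard silylation of a secondary alcohol; the TBS group is kept to the end and later steers the chair of the key step.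

Step 5
Reactants: 7 (R)-4-(TBS-oxy)-2,2,6-trimethylhept-6-enenitrile
Product: 9 (R)-4-(TBS-oxy)-2,2,6-trimethylhept-6-enal, via aldimine 8 (not isolated)
Conditions: i-Bu2AlH (1.3 equiv), toluene, −78 → 0 °C; then aq. AcOH/NaOAc (pH 5), rt
Reagents that add atoms: water, O
Why: Partial reduction of a nitrile by a dialkylaluminium hydride stops at the N-metallated imine, which hydrolyses to the aldehyde on buffered work-up; the α-carbon is quaternary, so neither enamine formation nor epimerisation is possible, and the silyl ether and alkene are inert.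

Step 6
Reactants: 9 (R)-4-(TBS-oxy)-2,2,6-trimethylhept-6-enal
Product: 11 (4S)-4-(TBS-oxy)-2,2-dimethyl-6-oxoheptanal, via ozonide 10 (not isolated)
Conditions: O3, CH2Cl2, −78 °C; then PPh3, −78 °C → rt
Reagents that add atoms: ozone, [O-][O+]=O
Why: Ozonolysis of a 1,1-disubstituted alkene with reductive work-up gives the methyl ketone; the aldehyde has no α-hydrogen and survives at −78 °C, and the descriptor changes from R to S only because the priorities change.

Step 7
Reactants: 11 (4S)-4-(TBS-oxy)-2,2-dimethyl-6-oxoheptanal
Product: 12 (1S,2R,4S)-4-(TBS-oxy)-2,6,6-trimethylcyclohexane-1,2-diol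
Conditions: SmI2 (2.5 equiv), t-BuOH (2 equiv), THF (0.01 M), −78 °C → rt; aq. NaHCO3/Na2S2O3
Reagents that add atoms: none
Why: Single-electron transfer from divalent samarium to the aldehyde, the more easily reduced carbonyl, gives a samarium ketyl at C6, which adds to the samarium-bound methyl ketone carbon C5; a second electron and protonation by t-BuOH deliver the diol. The closest known reaction type is the SmI2-mediated intramolecular pinacol coupling of 1,6-keto aldehydes to cis-cyclohexane-1,2-diols. The ring closes in the 6-exo-trig mode (radical at C6 onto C5=O, oxygen outside the ring). C5 is controlled by the C3 stereocentre: in the chair transition state one C1 methyl is necessarily axial, so the C3 siloxy group and the C5 methyl both take equatorial positions to avoid 1,3-diaxial contact with it, which places the C5 oxygen axial and trans to the C3 oxygen. C6 is controlled by samarium, which bridges both oxygens during bond formation and so delivers the C6 oxygen cis to the C5 oxygen; this centre is removed in step 8, so a lapse there costs nothing. The step needs reduction of the aldehyde before the ketone, which low temperature and the difference in reduction potential should secure, and ring closure before intermolecular coupling or simple reduction, which dilution and the gem-dimethyl group at C1 favour. The aldehyde has no α-hydrogen, and the siloxy group sits on the β-carbon of the ketone and not on an α-carbon, so neither enolisation of the aldehyde nor reductive loss of the siloxy group should intervene.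

Step 8
Reactants: 12 (1S,2R,4S)-4-(TBS-oxy)-2,6,6-trimethylcyclohexane-1,2-diol
Product: 13 (2R,4S)-4-(TBS-oxy)-2-hydroxy-2,6,6-trimethylcyclohexan-1-one
Conditions: (COCl)2, DMSO, CH2Cl2, −78 °C; then Et3N, −78 → 0 °C
Reagents that add atoms: none
Why: Swern oxidation of the secondary hydroxyl of a secondary/tertiary 1,2-diol, which does not cleave the glycol C–C bond; the product has no α-hydrogen, so C5 cannot epimerise.

Step 9
Reactants: 13 (2R,4S)-4-(TBS-oxy)-2-hydroxy-2,6,6-trimethylcyclohexan-1-one
Product: 14 (2R,4S)-4-(TBS-oxy)-2,6,6-trimethyl-2-(TES-oxy)cyclohexan-1-one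
Conditions: TESOTf, 2,6-lutidine, CH2Cl2, −78 → 0 °C
Reagents that add atoms: triethylsilyl trifluoromethanesulfonate, CC[Si](CC)(CC)OS(=O)(=O)C(F)(F)F
Why: Silyl triflate silylation of a hindered tertiary alcohol; the ketone cannot enolise, so no silyl enol ether competes, and the capped oxygen cannot chelate or quench the acetylide of step 10.

Step 10
Reactants: 14 (2R,4S)-4-(TBS-oxy)-2,6,6-trimethyl-2-(TES-oxy)cyclohexan-1-one; 15 (E)-3-methylpent-2-en-4-yn-1-ol
Product: 16 (1R,2R,4S)-4-(TBS-oxy)-1-[(3E)-5-hydroxy-3-methylpent-3-en-1-yn-1-yl]-2,6,6-trimethyl-2-(TES-oxy)cyclohexan-1-ol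
Conditions: 15 (2 equiv), n-BuLi (4 equiv), THF, −78 → 0 °C; then 14, −78 °C → rt; aq. NH4Cl
Reagents that add atoms: none
Why: 1,2-Addition of a lithium acetylide (as the alkoxide–acetylide dianion of 15) to a non-enolisable ketone; in the chair with the C3 siloxy group equatorial the axial C1 methyl and the axial C5 siloxy group block one face, so the slim nucleophile enters axially from the other and sets C6 with its hydroxyl cis to the C5 oxygen.

Step 11
Reactants: 16 (1R,2R,4S)-4-(TBS-oxy)-1-[(3E)-5-hydroxy-3-methylpent-3-en-1-yn-1-yl]-2,6,6-trimethyl-2-(TES-oxy)cyclohexan-1-ol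
Product: 17 (1S,2R,4S)-4-(TBS-oxy)-1-[(1E,3E)-5-hydroxy-3-methylpenta-1,3-dien-1-yl]-2,6,6-trimethyl-2-(TES-oxy)cyclohexan-1-ol
Conditions: NaAlH2(OCH2CH2OMe)2 (Red-Al, 4 equiv), THF, 0 °C → rt; aq. potassium sodium tartrate
Reagents that add atoms: none
Why: Alkoxide-directed trans-hydroalumination of a propargylic alcohol gives the E alkene at C7=C8 after protonolysis; the C9=C10 bond and the silyl ethers are not attacked, and the change of the C6 descriptor is due to priorities only.

Step 12
Reactants: 17 (1S,2R,4S)-4-(TBS-oxy)-1-[(1E,3E)-5-hydroxy-3-methylpenta-1,3-dien-1-yl]-2,6,6-trimethyl-2-(TES-oxy)cyclohexan-1-ol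
Product: 18 5-{[(2E,4E)-5-[(1S,2R,4S)-4-(TBS-oxy)-1-hydroxy-2,6,6-trimethyl-2-(TES-oxy)cyclohexyl]-3-methylpenta-2,4-dien-1-yl]sulfanyl}-1-phenyl-1H-tetrazole
Conditions: 1-phenyl-1H-tetrazole-5-thiol, PPh3, DIAD, THF, 0 °C → rt
Reagents that add atoms: 1-phenyl-1H-tetrazole-5-thiol, Sc1nnnn1-c1ccccc1
Why: Mitsunobu thioetherification of the primary allylic alcohol by direct SN2 displacement; the tertiary hydroxyl is not activated under these conditions.

Step 13
Reactants: 18 5-{[(2E,4E)-5-[(1S,2R,4S)-4-(TBS-oxy)-1-hydroxy-2,6,6-trimethyl-2-(TES-oxy)cyclohexyl]-3-methylpenta-2,4-dien-1-yl]sulfanyl}-1-phenyl-1H-tetrazole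
Product: 19 5-{[(2E,4E)-5-[(1S,2R,4S)-4-(TBS-oxy)-1-hydroxy-2,6,6-trimethyl-2-(TES-oxy)cyclohexyl]-3-methylpenta-2,4-dien-1-yl]sulfonyl}-1-phenyl-1H-tetrazole
Conditions: (NH4)6Mo7O24·4H2O (10 mol %), 30% aq. H2O2, EtOH, 0 °C → rt
Reagents that add atoms: hydrogen peroxide, OO
Why: (NH4)6Mo7O24-catalysed oxidation of a sulfide to the sulfone by H2O2, the usual chemoselective route to allylic tetrazolyl sulfones in the presence of alkenes; sulfur is oxidised much faster than the diene at low temperature.

Step 14
Reactants: 19 5-{[(2E,4E)-5-[(1S,2R,4S)-4-(TBS-oxy)-1-hydroxy-2,6,6-trimethyl-2-(TES-oxy)cyclohexyl]-3-methylpenta-2,4-dien-1-yl]sulfonyl}-1-phenyl-1H-tetrazole; 20 (2E,4E,6E)-2,7-dimethylocta-2,4,6-trienedial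
Product: 22 (all-E,3S,5R,6S)-3-(TBS-oxy)-6-hydroxy-5-(TES-oxy)-5,6-dihydro-12'-apo-β-caroten-12'-al, via 11Z isomer 21 (not isolated)
Conditions: 20 (3 equiv), KN(SiMe3)2 (1.2 equiv) added to the mixture, THF, −78 °C → rt; then EtOAc, 75 °C, dark, argon
Reagents that add atoms: none
Why: Julia–Kocienski olefination under Barbier conditions, with excess dialdehyde to hold the reaction at mono-olefination; the allylic sulfonyl CH2 is far more acidic than the tertiary hydroxyl, so little more than one equivalent of base is needed, and the 11Z isomer, strained by the C13 methyl group, should relax to the all-E compound on heating.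

Step 15
Reactants: 22 (all-E,3S,5R,6S)-3-(TBS-oxy)-6-hydroxy-5-(TES-oxy)-5,6-dihydro-12'-apo-β-caroten-12'-al
Product: 23 (all-E,3S,5R,8R)-3-(TBS-oxy)-5,8-epoxy-5,8-dihydro-12'-apo-β-caroten-12'-al
Conditions: (+)-camphor-10-sulfonic acid (10 mol %), CH2Cl2, 0 °C, dark; Et3N; chromatography on Et3N-deactivated SiO2
Reagents that add atoms: none
Why: Acid-induced cyclodehydration of a 5,6-dioxygenated end group to the 5,8-furanoid: the tertiary allylic C6 hydroxyl ionises to the polyenyl cation of the epoxide-to-furanoid rearrangement, the C5 oxygen closes on C8 and passes its silyl group to the water set free, while C3 and C5 are untouched. The closing oxygen meets either face of C8 and the doubly allylic C8–O bond can re-ionise, so no facial preference is assumed: 23 is taken from the mixture by chromatography, and the fraction of opposite C8 configuration can be resubmitted to the same acid, where it re-enters the common cation.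

Step 16
Reactants: 19 5-{[(2E,4E)-5-[(1S,2R,4S)-4-(TBS-oxy)-1-hydroxy-2,6,6-trimethyl-2-(TES-oxy)cyclohexyl]-3-methylpenta-2,4-dien-1-yl]sulfonyl}-1-phenyl-1H-tetrazole; 23 (all-E,3S,5R,8R)-3-(TBS-oxy)-5,8-epoxy-5,8-dihydro-12'-apo-β-caroten-12'-al
Product: 25 (all-E,3S,5R,8R,3'S,5'R,6'S)-3,3'-bis(TBS-oxy)-5'-(TES-oxy)-5,8-epoxy-5,8,5',6'-tetrahydro-β,β-caroten-6'-ol, via 11'Z isomer 24 (not isolated)
Conditions: KN(SiMe3)2 (1.2 equiv) added to the mixture, THF, −78 °C → rt; then EtOAc, 75 °C, dark, argon
Reagents that add atoms: none
Why: Second Julia–Kocienski olefination of the same sulfone, now forming C11'=C12'; base and neutral heating leave the C8–O bond and the C6' carbinol alone, and the strained 11'Z isomer should again relax thermally to the all-E chain.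

Step 17
Reactants: 25 (all-E,3S,5R,8R,3'S,5'R,6'S)-3,3'-bis(TBS-oxy)-5'-(TES-oxy)-5,8-epoxy-5,8,5',6'-tetrahydro-β,β-caroten-6'-ol
Product: 26 (3S,5R,8R,3'S,5'R,6'S)-5,8-epoxy-5,8,5',6'-tetrahydro-β,β-carotene-3,3',5',6'-tetrol
Conditions: Bu4NF (6 equiv), THF, 0 °C → rt, dark
Reagents that add atoms: none
Why: Fluoride-induced desilylation removes the two TBS ethers and the TES ether without acid, so the tertiary allylic alcohol and the doubly allylic ether are not ionised and no stereocentre is touched.

## Compound list

1 | (R)-epichlorohydrin | ClC[C@H]1CO1 | starting material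
2 | isopropenylmagnesium bromide | CC(=C)[Mg]Br | starting material
3 | (R)-1-chloro-4-methylpent-4-en-2-ol | ClC[C@H](O)CC(C)=C | intermediate
4 | (R)-2-(2-methylprop-2-en-1-yl)oxirane | C=C(C)C[C@@H]1CO1 | intermediate
5 | isobutyronitrile | CC(C)C#N | starting material
6 | (R)-4-hydroxy-2,2,6-trimethylhept-6-enenitrile | C=C(C)C[C@@H](O)CC(C)(C)C#N | intermediate
7 | (R)-4-(tert-butyldimethylsilyloxy)-2,2,6-trimethylhept-6-enenitrile | C=C(C)C[C@@H](O[Si](C)(C)C(C)(C)C)CC(C)(C)C#N | intermediate
8 | (R)-4-(tert-butyldimethylsilyloxy)-2,2,6-trimethylhept-6-en-1-imine (aldimine, not isolated) | C=C(C)C[C@@H](O[Si](C)(C)C(C)(C)C)CC(C)(C)C=N | intermediate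
9 | (R)-4-(tert-butyldimethylsilyloxy)-2,2,6-trimethylhept-6-enal | C=C(C)C[C@@H](O[Si](C)(C)C(C)(C)C)CC(C)(C)C=O | intermediate
10 | (4S)-4-(tert-butyldimethylsilyloxy)-2,2-dimethyl-5-(3-methyl-1,2,4-trioxolan-3-yl)pentanal (ozonide, both configurations at the trioxolane carbon, not isolated) | CC1(C[C@@H](O[Si](C)(C)C(C)(C)C)CC(C)(C)C=O)OCOO1 | intermediate
11 | (4S)-4-(tert-butyldimethylsilyloxy)-2,2-dimethyl-6-oxoheptanal | O=CC(C)(C)C[C@H](O[Si](C)(C)C(C)(C)C)CC(C)=O | intermediate
12 | (1S,2R,4S)-4-(tert-butyldimethylsilyloxy)-2,6,6-trimethylcyclohexane-1,2-diol | O[C@H]1C(C)(C)C[C@H](O[Si](C)(C)C(C)(C)C)C[C@@]1(C)O | intermediate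
13 | (2R,4S)-4-(tert-butyldimethylsilyloxy)-2-hydroxy-2,6,6-trimethylcyclohexan-1-one | O=C1C(C)(C)C[C@H](O[Si](C)(C)C(C)(C)C)C[C@@]1(C)O | intermediate
14 | (2R,4S)-4-(tert-butyldimethylsilyloxy)-2,6,6-trimethyl-2-(triethylsilyloxy)cyclohexan-1-one | O=C1C(C)(C)C[C@H](O[Si](C)(C)C(C)(C)C)C[C@@]1(C)O[Si](CC)(CC)CC | intermediate
15 | (E)-3-methylpent-2-en-4-yn-1-ol | C#C/C(C)=C/CO | starting material
16 | (1R,2R,4S)-4-(tert-butyldimethylsilyloxy)-1-[(3E)-5-hydroxy-3-methylpent-3-en-1-yn-1-yl]-2,6,6-trimethyl-2-(triethylsilyloxy)cyclohexan-1-ol | OC/C=C(C)/C#C[C@]1(O)C(C)(C)C[C@H](O[Si](C)(C)C(C)(C)C)C[C@@]1(C)O[Si](CC)(CC)CC | intermediate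
17 | (1S,2R,4S)-4-(tert-butyldimethylsilyloxy)-1-[(1E,3E)-5-hydroxy-3-methylpenta-1,3-dien-1-yl]-2,6,6-trimethyl-2-(triethylsilyloxy)cyclohexan-1-ol | OC/C=C(C)/C=C/[C@]1(O)C(C)(C)C[C@H](O[Si](C)(C)C(C)(C)C)C[C@@]1(C)O[Si](CC)(CC)CC | intermediate
18 | 5-{[(2E,4E)-5-[(1S,2R,4S)-4-(tert-butyldimethylsilyloxy)-1-hydroxy-2,6,6-trimethyl-2-(triethylsilyloxy)cyclohexyl]-3-methylpenta-2,4-dien-1-yl]sulfanyl}-1-phenyl-1H-tetrazole | CC(/C=C/[C@]1(O)C(C)(C)C[C@H](O[Si](C)(C)C(C)(C)C)C[C@@]1(C)O[Si](CC)(CC)CC)=C\CSc1nnnn1-c1ccccc1 | intermediate
19 | 5-{[(2E,4E)-5-[(1S,2R,4S)-4-(tert-butyldimethylsilyloxy)-1-hydroxy-2,6,6-trimethyl-2-(triethylsilyloxy)cyclohexyl]-3-methylpenta-2,4-dien-1-yl]sulfonyl}-1-phenyl-1H-tetrazole | CC(/C=C/[C@]1(O)C(C)(C)C[C@H](O[Si](C)(C)C(C)(C)C)C[C@@]1(C)O[Si](CC)(CC)CC)=C\CS(=O)(=O)c1nnnn1-c1ccccc1 | intermediate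
20 | (2E,4E,6E)-2,7-dimethylocta-2,4,6-trienedial | O=C/C(C)=C/C=C/C=C(C)/C=O | starting material
21 | (11Z)-isomer of 22 (not isolated) | O=C/C(C)=C/C=C/C=C(C)/C=C\C=C(C)\C=C\[C@]1(O)C(C)(C)C[C@H](O[Si](C)(C)C(C)(C)C)C[C@@]1(C)O[Si](CC)(CC)CC | intermediate
22 | (all-E,3S,5R,6S)-3-(tert-butyldimethylsilyloxy)-6-hydroxy-5-(triethylsilyloxy)-5,6-dihydro-12'-apo-β-caroten-12'-al | O=C/C(C)=C/C=C/C=C(C)/C=C/C=C(C)/C=C/[C@]1(O)C(C)(C)C[C@H](O[Si](C)(C)C(C)(C)C)C[C@@]1(C)O[Si](CC)(CC)CC | intermediate
23 | (all-E,3S,5R,8R)-3-(tert-butyldimethylsilyloxy)-5,8-epoxy-5,8-dihydro-12'-apo-β-caroten-12'-al | O=C/C(C)=C/C=C/C=C(C)/C=C/C=C(\C)[C@H]1C=C2C(C)(C)C[C@H](O[Si](C)(C)C(C)(C)C)C[C@@]2(C)O1 | intermediate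
24 | (11'Z)-isomer of 25 (not isolated) | CC(/C=C\C=C(C)\C=C\[C@]1(O)C(C)(C)C[C@H](O[Si](C)(C)C(C)(C)C)C[C@@]1(C)O[Si](CC)(CC)CC)=C\C=C\C=C(C)\C=C\C=C(/C)[C@H]1C=C2C(C)(C)C[C@H](O[Si](C)(C)C(C)(C)C)C[C@@]2(C)O1 | intermediate
25 | (all-E,3S,5R,8R,3'S,5'R,6'S)-3,3'-bis(tert-butyldimethylsilyloxy)-5'-(triethylsilyloxy)-5,8-epoxy-5,8,5',6'-tetrahydro-β,β-caroten-6'-ol | CC(/C=C/C=C(C)/C=C/[C@]1(O)C(C)(C)C[C@H](O[Si](C)(C)C(C)(C)C)C[C@@]1(C)O[Si](CC)(CC)CC)=C\C=C\C=C(C)\C=C\C=C(/C)[C@H]1C=C2C(C)(C)C[C@H](O[Si](C)(C)C(C)(C)C)C[C@@]2(C)O1 | intermediate
26 | (3S,5R,8R,3'S,5'R,6'S)-5,8-epoxy-5,8,5',6'-tetrahydro-β,β-carotene-3,3',5',6'-tetrol | CC(/C=C/C=C(C)/C=C/[C@]1(O)C(C)(C)C[C@H](O)C[C@@]1(C)O)=C\C=C\C=C(C)\C=C\C=C(/C)[C@H]1C=C2C(C)(C)C[C@H](O)C[C@@]2(C)O1 | target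

## Step count and risks

Total step count: 17. Longest linear sequence: 17 steps (1 to 26; sulfone 19 enters twice, in steps 14 and 16).

Least certain steps:

**Step 7 (key step).** Most likely to go wrong is ring closure losing out to plain reduction of the hindered aldehyde or to intermolecular coupling, because the ketyl sits next to a quaternary carbon. Insufficient facial bias at C5 is the second risk, if the chair with the equatorial siloxy group is less dominant than expected. Fallback: from 11 the same C5–C6 bond would be formed by an intramolecular crossed aldehyde–ketone benzoin reaction, with the carbene generated from 3-benzyl-5-(2-hydroxyethyl)-4-methylthiazolium chloride and Et3N in t-BuOH. The acyl anion equivalent of the aldehyde adds to the methyl ketone through the same chair and gives the hydroxy ketone 13 directly, so the route is rejoined at 13 and step 8 is skipped. This detour passes through no new isolated compound (F0).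

**Step 15.** Most likely to go wrong is closure without facial preference at C8 together with loss of stereochemical definition by reversible ionisation of the doubly allylic C8–O bond, poor chromatographic resolution of the two C8 configurations at the C25 stage, and consumption of the long polyenyl cation by proton loss or intermolecular capture. Fallback: the ring closure is moved to the small sulfone and the roles of the two halves are exchanged. From 19, the same acid treatment would give the furanoid C15 sulfone 5-{[(2E)-3-[(3S,5R,8R)-3-(TBS-oxy)-5,8-epoxy ring unit]but-2-en-1-yl]sulfonyl}-1-phenyl-1H-tetrazole F1 beside its C8 epimer F2. These should be separable by crystallisation or chromatography, and F2 would be re-equilibrated. Julia–Kocienski coupling of F1 with the hydroxy aldehyde 22, already on the route, followed by thermal equilibration of the 11Z isomer of 25 F3, comes back to the route at 25, and 23 is no longer needed.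

**Step 10.** Most likely to go wrong is failure of the poorly soluble dianion to add to the doubly α-quaternary carbonyl, or migration of the triethylsilyl group between the two vicinal tertiary oxygens in the alkoxide formed. Fallback: from 14, addition of ethynylmagnesium bromide (HC≡CMgBr, THF, 0 °C → rt), a smaller and monoanionic nucleophile, would give (1R,2R,4S)-4-(TBS-oxy)-1-ethynyl-2,6,6-trimethyl-2-(TES-oxy)cyclohexan-1-ol F4. Sonogashira coupling of F4 with (E)-3-iodobut-2-en-1-ol (PdCl2(PPh3)2, CuI, i-Pr2NH) then builds the enyne on the ring and returns to the route at 16.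

**Step 13.** Most likely to go wrong is hydroxyl-directed epoxidation of the C7=C8 bond by the peroxo species formed from (NH4)6Mo7O24 and H2O2, or acid-promoted ionisation of the free tertiary allylic alcohol in the aqueous ethanolic medium. Fallback: from 18 the tertiary hydroxyl is masked first (TMSOTf, 2,6-lutidine) as the trimethylsilyl ether of 18 F5. F5 is oxidised under the conditions of step 13 to the trimethylsilyl ether of 19 F6, and the trimethylsilyl group alone is removed with Bu4NF buffered with AcOH at 0 °C, which returns to the route at 19.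

## Further compounds

F0 | step 7 | none | none
F1 | step 15 | 5-{[(2E)-3-[(2R,6S,7aR)-6-(tert-butyldimethylsilyloxy)-4,4,7a-trimethyl-2,4,5,6,7,7a-hexahydro-1-benzofuran-2-yl]but-2-en-1-yl]sulfonyl}-1-phenyl-1H-tetrazole (carotenoid descriptors 3S,5R,8R) | C/C(=C\CS(=O)(=O)c1nnnn1-c1ccccc1)[C@H]1C=C2C(C)(C)C[C@H](O[Si](C)(C)C(C)(C)C)C[C@@]2(C)O1
F2 | step 15 | C8 epimer of F1 (carotenoid descriptors 3S,5R,8S) | C/C(=C\CS(=O)(=O)c1nnnn1-c1ccccc1)[C@@H]1C=C2C(C)(C)C[C@H](O[Si](C)(C)C(C)(C)C)C[C@@]2(C)O1
F3 | step 15 | (11Z)-isomer of 25 | CC(/C=C/C=C(C)/C=C/[C@]1(O)C(C)(C)C[C@H](O[Si](C)(C)C(C)(C)C)C[C@@]1(C)O[Si](CC)(CC)CC)=C\C=C\C=C(C)\C=C/C=C(\C)[C@H]1C=C2C(C)(C)C[C@H](O[Si](C)(C)C(C)(C)C)C[C@@]2(C)O1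
F4 | step 10 | (1R,2R,4S)-4-(tert-butyldimethylsilyloxy)-1-ethynyl-2,6,6-trimethyl-2-(triethylsilyloxy)cyclohexan-1-ol | C#C[C@]1(O)C(C)(C)C[C@H](O[Si](C)(C)C(C)(C)C)C[C@@]1(C)O[Si](CC)(CC)CC
F5 | step 13 | trimethylsilyl ether of 18 at the tertiary C6 hydroxyl | CC(/C=C/[C@]1(O[Si](C)(C)C)C(C)(C)C[C@H](O[Si](C)(C)C(C)(C)C)C[C@@]1(C)O[Si](CC)(CC)CC)=C\CSc1nnnn1-c1ccccc1
F6 | step 13 | trimethylsilyl ether of 19 at the tertiary C6 hydroxyl | CC(/C=C/[C@]1(O[Si](C)(C)C)C(C)(C)C[C@H](O[Si](C)(C)C(C)(C)C)C[C@@]1(C)O[Si](CC)(CC)CC)=C\CS(=O)(=O)c1nnnn1-c1ccccc1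
A1 | alternative 1 | 15,15'-didehydro derivative of 26 | CC(/C=C/C=C(C)/C=C/[C@]1(O)C(C)(C)C[C@H](O)C[C@@]1(C)O)=C\C#C/C=C(C)/C=C/C=C(\C)[C@H]1C=C2C(C)(C)C[C@H](O)C[C@@]2(C)O1
A2 | alternative 1 | triol-end C19 tetraenyl iodide | CC(/C=C/C=C(C)/C=C/[C@]1(O)C(C)(C)C[C@H](O)C[C@@]1(C)O)=C\I
A3 | alternative 1 | furanoid C19 trienyl iodide | I/C=C(C)/C=C/C=C(\C)[C@H]1C=C2C(C)(C)C[C@H](O)C[C@@]2(C)O1
A4 | alternative 1 | ethynyltrimethylsilane | C#C[Si](C)(C)C
A5 | alternative 2 | cis-5',6'-cyclic carbonate of the C15 triol dienoate | CCOC(=O)/C=C(C)/C=C/[C@]1(OC(=O)O2)C(C)(C)C[C@H](O)C[C@]12C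
A6 | alternative 2 | anti-5',6'-epoxy C15 dienoate (3'S,5'R,6'S) | CCOC(=O)/C=C(C)/C=C/[C@]1(O2)C(C)(C)C[C@H](O)C[C@]12C
A7 | alternative 3 | furanoid C15 bis-silyl ether (3S,5R,8R) | CC(C)(C)[Si](C)(C)OC/C=C(\C)[C@H]1C=C2C(C)(C)C[C@H](O[Si](C)(C)C(C)(C)C)C[C@@]2(C)O1
A8 | alternative 3 | hydroxy vinylallene with the 6S axis (3S,5R,6S) | CC(C)(C)[Si](C)(C)OC/C=C(\C)C=[C@]=C1C(C)(C)C[C@H](O[Si](C)(C)C(C)(C)C)C[C@@]1(C)O
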